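The synthesis rests on one disconnection: the bond between the β-carbon of the enone that carries the 2,4-dihydroxyphenyl ketone (ring D) and the carbon of the para-phenylene ether ring (ring C) that lies para to the diaryl ether oxygen. A Mizoroki–Heck arylation makes this bond and, by syn-insertion and syn-β-hydride elimination, sets the second E-enone in the same operation. It exploits the fact that ring C is a simple 1,4-disubstituted arene whose styrenic carbon can enter as C–I. The precursors are an iodinated diaryl ether chalcone (rings A, B and C complete) and a MOM-protected aryl vinyl ketone (ring D); one acidic step then frees the three phenols.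

Key step: step 7

Assumption: the MOM-protected aldehyde used in step 3 is taken as a purchasable building block (otherwise one MOM protection of 4-hydroxybenzaldehyde supplies it). Ring A is the 2-hydroxy-4-methoxyphenyl ketone ring and ring B the 4-hydroxyphenyl ring.

Step 1
Reactants: 1 methoxyhydroquinone (2-methoxybenzene-1,4-diol)
Product: 3 1-(2,5-dihydroxy-4-methoxyphenyl)ethanone, via difluoroboron chelate 2 (not isolated)
Conditions: AcOH, BF3·OEt2 (3 equiv), 90 °C; then H2O/EtOH, 80 °C
Reagents that add atoms: acetic acid, CC(=O)O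
Why: Friedel–Crafts (Nencki-type) C-acylation should occur at the ring carbon para to the methoxy group and ortho to a hydroxyl, the most activated unhindered site, and the ortho-hydroxy ketone is held as its difluoroboron chelate, which stops a second acylation and is hydrolysed on aqueous work-up.

Step 2
Reactants: 3 1-(2,5-dihydroxy-4-methoxyphenyl)ethanone; 4 1,4-diiodobenzene (3 equiv)
Product: 5 1-[2-hydroxy-5-(4-iodophenoxy)-4-methoxyphenyl]ethanone
Conditions: CuI (10 mol %), picolinic acid (20 mol %), K3PO4, DMSO, 80 °C, N2 (degassed)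
Reagents that add atoms: none
Why: Ullmann-type copper-catalysed diaryl ether synthesis should take place at the 5-OH, the only phenol not hydrogen-bonded to and conjugated with the acetyl group, while the excess of diiodide holds the coupling at the mono-ether stage and leaves one C–I bond for step 7.

Step 3
Reactants: 5 1-[2-hydroxy-5-(4-iodophenoxy)-4-methoxyphenyl]ethanone; 6 4-(methoxymethoxy)benzaldehyde
Product: 8 (E)-1-[2-hydroxy-5-(4-iodophenoxy)-4-methoxyphenyl]-3-[4-(methoxymethoxy)phenyl]prop-2-en-1-one, via aldol adduct 7 (not isolated)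
Conditions: KOH (50 % aq.), EtOH, rt; then aq. AcOH to pH 6, 0 °C
Reagents that add atoms: none
Why: Claisen–Schmidt aldol condensation, in which the methyl ketone enolate adds to the non-enolisable aldehyde and E1cB dehydration of the aldol gives the thermodynamically preferred E-enone, with the aryl iodide and the MOM ether inert to aqueous-alcoholic KOH.

Step 4
Reactants: 9 2,4-dihydroxybenzaldehyde
Product: 10 2,4-bis(methoxymethoxy)benzaldehyde
Conditions: NaH (2.5 equiv), MOMCl (2.5 equiv), DMF, 0 °C to rt
Reagents that add atoms: chloromethyl methyl ether, COCCl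
Why: Williamson-type O-alkylation of both sodium phenoxides (MOM protection), NaH being strong enough to bring the hydrogen-bonded ortho-hydroxyl into reaction.

Step 5
Reactants: 10 2,4-bis(methoxymethoxy)benzaldehyde
Product: 11 1-[2,4-bis(methoxymethoxy)phenyl]prop-2-en-1-ol (racemic)
Conditions: CH2=CHMgBr, THF, −78 to 0 °C; then aq. NH4Cl
Reagents that add atoms: vinylmagnesium bromide, C=C[Mg]Br
Why: Grignard 1,2-addition to the aldehyde, tolerated by the MOM acetals, should give the carbinol as a racemate, which is of no consequence because this centre becomes the ketone in step 6.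

Step 6
Reactants: 11 1-[2,4-bis(methoxymethoxy)phenyl]prop-2-en-1-ol
Product: 12 1-[2,4-bis(methoxymethoxy)phenyl]prop-2-en-1-one
Conditions: activated MnO2 (15 equiv), CH2Cl2, rt; filtration through Celite, used at once
Reagents that add atoms: none
Why: MnO2 oxidation of an alcohol that is both allylic and benzylic proceeds under neutral heterogeneous conditions, so the aryl vinyl ketone is released without acid or base that would start its polymerisation.

Step 7
Reactants: 8 (E)-1-[2-hydroxy-5-(4-iodophenoxy)-4-methoxyphenyl]-3-[4-(methoxymethoxy)phenyl]prop-2-en-1-one; 12 1-[2,4-bis(methoxymethoxy)phenyl]prop-2-en-1-one (1.5 equiv)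
Product: 13 (E)-1-[2,4-bis(methoxymethoxy)phenyl]-3-[4-[4-hydroxy-2-methoxy-5-[(E)-3-[4-(methoxymethoxy)phenyl]prop-2-enoyl]phenoxy]phenyl]prop-2-en-1-one
Conditions: Pd(OAc)2 (5 mol %), n-Bu4NCl, NaHCO3, BHT (cat.), DMF, 60 °C
Reagents that add atoms: none
Why: Mizoroki–Heck reaction under Jeffery phase-transfer conditions, the closest precedent being the known chalcone synthesis from aryl iodides and aryl vinyl ketones: zerovalent palladium formed in situ from Pd(OAc)2 inserts into the C–I bond on ring C of 8, the terminal alkene of 12 coordinates, and syn-carbopalladation delivers the aryl group to the unsubstituted β-carbon, which creates the ring C–CH bond. Rotation about the new C–C single bond and syn-β-hydride elimination from the conformer with the aryl and aroyl groups anti should then release the E-enone, and NaHCO3 regenerates the zerovalent catalyst. No ring is closed and no stereocentre is formed; the only stereochemical element is the alkene geometry, controlled by this syn-elimination and by the thermodynamic preference for the E-chalcone. The step needs β- over α-arylation, which the polarised monosubstituted enone secures, and reaction at the vinyl ketone in preference to the 1,2-disubstituted enone already present in 8, which inserts far more slowly. The weak base and the hydrogen-bonded state of the 2-OH on ring A should hold back oxa-Michael closure to a flavanone, while the MOM ether ortho to the ketone of 12 rules out the chromanone closure that a free phenol would undergo.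

Step 8
Reactants: 13 (E)-1-[2,4-bis(methoxymethoxy)phenyl]-3-[4-[4-hydroxy-2-methoxy-5-[(E)-3-[4-(methoxymethoxy)phenyl]prop-2-enoyl]phenoxy]phenyl]prop-2-en-1-one
Product: 14 rhuschalcone III, (E)-1-(2,4-dihydroxyphenyl)-3-[4-[4-hydroxy-5-[(E)-3-(4-hydroxyphenyl)prop-2-enoyl]-2-methoxyphenoxy]phenyl]prop-2-en-1-one
Conditions: 3 M aq. HCl, MeOH/THF, 50 °C, short reaction time
Reagents that add atoms: none
Why: acid-catalysed acetal cleavage (transacetalisation to methanol) should remove all three MOM ethers while the methyl ether, the diaryl ether and both E-enones are stable to dilute acid, and the short exposure limits acid-promoted chalcone-to-flavanone cyclisation.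

Compound list
1 | methoxyhydroquinone (2-methoxybenzene-1,4-diol) | COc1cc(O)ccc1O | starting material
2 | difluoroboron chelate of 1-(2,5-dihydroxy-4-methoxyphenyl)ethanone (O–BF2–O bridge between the ketone oxygen and the ortho-phenol oxygen) | CC1=[O+][B-](F)(F)Oc2cc(OC)c(O)cc21 | intermediate
3 | 1-(2,5-dihydroxy-4-methoxyphenyl)ethanone | CC(=O)c1cc(O)c(OC)cc1O | intermediate
4 | 1,4-diiodobenzene | Ic1ccc(I)cc1 | starting material
5 | 1-[2-hydroxy-5-(4-iodophenoxy)-4-methoxyphenyl]ethanone | CC(=O)c1cc(Oc2ccc(I)cc2)c(OC)cc1O | intermediate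
6 | 4-(methoxymethoxy)benzaldehyde | COCOc1ccc(C=O)cc1 | starting material
7 | aldol adduct, 3-hydroxy-1-[2-hydroxy-5-(4-iodophenoxy)-4-methoxyphenyl]-3-[4-(methoxymethoxy)phenyl]propan-1-one (racemic) | COCOc1ccc(C(O)CC(=O)c2cc(Oc3ccc(I)cc3)c(OC)cc2O)cc1 | intermediate
8 | (E)-1-[2-hydroxy-5-(4-iodophenoxy)-4-methoxyphenyl]-3-[4-(methoxymethoxy)phenyl]prop-2-en-1-one | COCOc1ccc(/C=C/C(=O)c2cc(Oc3ccc(I)cc3)c(OC)cc2O)cc1 | intermediate
9 | 2,4-dihydroxybenzaldehyde | O=Cc1ccc(O)cc1O | starting material
10 | 2,4-bis(methoxymethoxy)benzaldehyde | COCOc1ccc(C=O)c(OCOC)c1 | intermediate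
11 | 1-[2,4-bis(methoxymethoxy)phenyl]prop-2-en-1-ol (racemic) | C=CC(O)c1ccc(OCOC)cc1OCOC | intermediate
12 | 1-[2,4-bis(methoxymethoxy)phenyl]prop-2-en-1-one | C=CC(=O)c1ccc(OCOC)cc1OCOC | intermediate
13 | (E)-1-[2,4-bis(methoxymethoxy)phenyl]-3-[4-[4-hydroxy-2-methoxy-5-[(E)-3-[4-(methoxymethoxy)phenyl]prop-2-enoyl]phenoxy]phenyl]prop-2-en-1-one | COCOc1ccc(/C=C/C(=O)c2cc(Oc3ccc(/C=C/C(=O)c4ccc(OCOC)cc4OCOC)cc3)c(OC)cc2O)cc1 | intermediate
14 | rhuschalcone III, (E)-1-(2,4-dihydroxyphenyl)-3-[4-[4-hydroxy-5-[(E)-3-(4-hydroxyphenyl)prop-2-enoyl]-2-methoxyphenoxy]phenyl]prop-2-en-1-one | COc1cc(O)c(C(=O)/C=C/c2ccc(O)cc2)cc1Oc1ccc(/C=C/C(=O)c2ccc(O)cc2O)cc1 | target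

Total step count: 8 steps.
Longest linear sequence: 5 steps (steps 1, 2, 3, 7, 8; the ring D branch, steps 4, 5, 6, 7, 8, is equally long).

Steps most likely to fail

Step 7. The vinyl ketone may polymerise or take up the ring A phenoxide in a conjugate addition faster than it is carbopalladated, and base may close the free 2-hydroxychalcone to a flavanone. The fallback sets out from 10 and 8 and comes back at 13; it forms the same ring C–carbon bond as an aryl–alkyne bond. Ethynylmagnesium bromide in THF at 0 °C should add to aldehyde 10 to give 1-[2,4-bis(methoxymethoxy)phenyl]prop-2-yn-1-ol F1. Sonogashira coupling of this alkynol with iodide 8 (PdCl2(PPh3)2, CuI, Et3N, THF, rt) should give (E)-1-[5-[4-[3-[2,4-bis(methoxymethoxy)phenyl]-3-hydroxyprop-1-ynyl]phenoxy]-2-hydroxy-4-methoxyphenyl]-3-[4-(methoxymethoxy)phenyl]prop-2-en-1-one F2. Base-mediated propargylic alcohol-to-enone redox isomerisation (catalytic DBU, THF, 60 °C), the second half of the known coupling–isomerisation route to chalcones, should then deliver E-enone 13 without ever handling a vinyl ketone.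

Step 2. Arylation may run on at both phenols or at both C–I bonds, and copper may oxidise the hydroquinone to a quinone. The fallback sets out from 3 and comes back at 5; it replaces the copper coupling by a metal-free SNAr and installs iodine afterwards. 1-Fluoro-4-nitrobenzene with K2CO3 (1 equiv) in DMF at 70 °C should arylate only the non-chelated 5-OH to give 1-[2-hydroxy-4-methoxy-5-(4-nitrophenoxy)phenyl]ethanone F3. Iron powder with NH4Cl in EtOH/H2O at 70 °C should reduce the nitro group to 1-[5-(4-aminophenoxy)-2-hydroxy-4-methoxyphenyl]ethanone F4. Diazotisation–iodination in one pot (NaNO2, p-TsOH·H2O, KI, MeCN/H2O, 10 °C to rt) should then pass through 4-(5-acetyl-4-hydroxy-2-methoxyphenoxy)benzenediazonium p-toluenesulfonate F5, which is not isolated and loses nitrogen to iodide to give 5.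

Step 6. The aryl vinyl ketone may polymerise or dimerise by hetero-Diels–Alder reaction during concentration and storage. The fallback sets out from 11 (with 8) and comes back at 13; it reverses the order of oxidation and arylation so that no vinyl ketone is ever isolated. A silver-assisted Heck arylation of allylic alcohol 11 with iodide 8 (Pd(OAc)2, Ag2CO3, DMF, 60 °C), in which the silver salt suppresses the hydride re-addition that would lead to the saturated ketone, should give (E)-1-[5-[4-[(E)-3-[2,4-bis(methoxymethoxy)phenyl]-3-hydroxyprop-1-enyl]phenoxy]-2-hydroxy-4-methoxyphenyl]-3-[4-(methoxymethoxy)phenyl]prop-2-en-1-one F6. MnO2 in CH2Cl2 at rt should then oxidise this 1,3-diarylallyl alcohol to 13.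

Further compounds
F1 | step 7 | 1-[2,4-bis(methoxymethoxy)phenyl]prop-2-yn-1-ol (racemic) | C#CC(O)c1ccc(OCOC)cc1OCOC
F2 | step 7 | (E)-1-[5-[4-[3-[2,4-bis(methoxymethoxy)phenyl]-3-hydroxyprop-1-ynyl]phenoxy]-2-hydroxy-4-methoxyphenyl]-3-[4-(methoxymethoxy)phenyl]prop-2-en-1-one (racemic) | COCOc1ccc(/C=C/C(=O)c2cc(Oc3ccc(C#CC(O)c4ccc(OCOC)cc4OCOC)cc3)c(OC)cc2O)cc1
F3 | step 2 | 1-[2-hydroxy-4-methoxy-5-(4-nitrophenoxy)phenyl]ethanone | CC(=O)c1cc(Oc2ccc([N+](=O)[O-])cc2)c(OC)cc1O
F4 | step 2 | 1-[5-(4-aminophenoxy)-2-hydroxy-4-methoxyphenyl]ethanone | CC(=O)c1cc(Oc2ccc(N)cc2)c(OC)cc1O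
F5 | step 2 | 4-(5-acetyl-4-hydroxy-2-methoxyphenoxy)benzenediazonium p-toluenesulfonate | CC(=O)c1cc(Oc2ccc([N+]#N)cc2)c(OC)cc1O.Cc1ccc(S(=O)(=O)[O-])cc1
F6 | step 6 | (E)-1-[5-[4-[(E)-3-[2,4-bis(methoxymethoxy)phenyl]-3-hydroxyprop-1-enyl]phenoxy]-2-hydroxy-4-methoxyphenyl]-3-[4-(methoxymethoxy)phenyl]prop-2-en-1-one (racemic at the carbinol) | COCOc1ccc(/C=C/C(=O)c2cc(Oc3ccc(/C=C/C(O)c4ccc(OCOC)cc4OCOC)cc3)c(OC)cc2O)cc1
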